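**Retrosynthetic overview**

- The strategy rests on C8: it carries the aryl ether oxygen O4' of ring B and lies between the benzylic carbinol C7 on ring A and C9, so it is treated as a carbene carbon that bears C9 as an ester.
- Key disconnections: O4'–C8 and C7–C8, both made in one three-component coupling of ethyl diazoacetate, a ring B phenol and vanillin acetate under Rh2(OAc)4 and a chiral phosphoric acid. This step sets C7 and C8.
- Ring B phenol: acetosyringone is O-allylated, α-hydroxylated to the hydroxy dimethyl ketal (the masked ketol), silylated and deallylated.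
- End game: LiBH4 turns the ester into the C9 alcohol and removes the acetate, then dilute acid frees the ketol.
- No ring is formed; rings A and B come from the starting materials.

Key step: step 5

Assumptions: vanillin acetate is bought. Which enantiomer of the phosphoric acid delivers the (2R,3R) adduct is to be established on a first run. The target is (7R,8S), the erythro isomer (7-OH and 8-OAr anti in the zigzag drawing). Ketal-bearing intermediates are worked up without acid and purified on Et3N-treated silica.

**Route**

Step 1
Reactants: 1 acetosyringone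
Product: 2 1-[4-(allyloxy)-3,5-dimethoxyphenyl]ethan-1-one
Conditions: allyl bromide, K2CO3, DMF, 60 °C
Reagents that add atoms: allyl bromide, C=CCBr
Why: Williamson ether synthesis: the phenoxide of 1, although flanked by two methoxy groups, should be alkylated readily by the reactive allylic bromide, and the allyl ether shields the phenol from the oxidant of step 2.

Step 2
Reactants: 2 1-[4-(allyloxy)-3,5-dimethoxyphenyl]ethan-1-one
Product: 3 2-[4-(allyloxy)-3,5-dimethoxyphenyl]-2,2-dimethoxyethan-1-ol
Conditions: KOH (3 equiv), MeOH, 0 °C; then PhI(OAc)2 (1.1 equiv), 0 °C to rt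
Reagents that add atoms: methanol, CO
Why: Moriarty α-hydroxylation with trivalent iodine: the enolate of 2 attacks iodine, methoxide adds to the carbonyl group, the alkoxide expels iodobenzene to give a methoxy epoxide and methanol opens it at the acetal carbon, so the ketone should emerge masked as its dimethyl ketal with the former carbonyl oxygen as the primary hydroxyl, the isolated allyl double bond not being engaged in this basic medium.

Step 3
Reactants: 3 2-[4-(allyloxy)-3,5-dimethoxyphenyl]-2,2-dimethoxyethan-1-ol
Product: 4 tert-butyl{2-[4-(allyloxy)-3,5-dimethoxyphenyl]-2,2-dimethoxyethoxy}dimethylsilane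
Conditions: TBSCl, imidazole, DMF, rt
Reagents that add atoms: TBSCl, CC(C)(C)[Si](C)(C)Cl
Why: Silyl ether formation: the unhindered primary alcohol is silylated under imidazole buffering that leaves the acid-labile ketal untouched, which removes the only O–H that could compete with the phenol for the carbenoid in step 5.

Step 4
Reactants: 4 tert-butyl{2-[4-(allyloxy)-3,5-dimethoxyphenyl]-2,2-dimethoxyethoxy}dimethylsilane
Product: 5 4-[2-(tert-butyldimethylsilyloxy)-1,1-dimethoxyethyl]-2,6-dimethoxyphenol
Conditions: Pd(PPh3)4 (3 mol %), morpholine (5 equiv), THF, rt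
Reagents that add atoms: none
Why: Tsuji–Trost deallylation: zerovalent palladium ionises the allyl aryl ether to a π-allyl complex and the phenoxide, morpholine takes up the allyl group, and the neutral to basic medium spares ketal and silyl ether.

Step 5
Reactants: 5 4-[2-(tert-butyldimethylsilyloxy)-1,1-dimethoxyethyl]-2,6-dimethoxyphenol; 6 4-formyl-2-methoxyphenyl acetate (vanillin acetate); 7 ethyl diazoacetate
Product: 10 ethyl (2R,3R)-3-(4-acetoxy-3-methoxyphenyl)-3-hydroxy-2-{4-[2-(tert-butyldimethylsilyloxy)-1,1-dimethoxyethyl]-2,6-dimethoxyphenoxy}propanoate, via dirhodium carbenoid 8 (not isolated), via enol of the oxonium ylide 9 (not isolated)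
Conditions: Rh2(OAc)4 (2 mol %), TRIP [3,3'-bis(2,4,6-triisopropylphenyl)-1,1'-binaphthyl-2,2'-diyl hydrogen phosphate] (10 mol %, the enantiomer that delivers the (2R,3R) adduct), 4 Å MS, CH2Cl2, 0 °C; 7 (1.5 equiv) added over 4 h to 5 (1 equiv) and 6 (2 equiv)
Reagents that add atoms: none
Why: Proposed new method: Rh2(OAc)4 should expel N2 from 7 to give the divalent-rhodium carbenoid 8, the hindered but flat phenol 5 adds through oxygen, and the protic oxonium ylide (free enol 9 once rhodium has left) is caught by aldehyde 6 in an aldol-type addition before the 1,2-proton shift that would end in plain O–H insertion, so that O4'–C8 and C7–C8 are made in one operation and no ring is closed. The closest known reaction type is the three-component coupling of aryl diazoacetates, alcohols and aldehydes or imines under Rh2(OAc)4 and a chiral phosphoric acid by interception of oxonium ylides; an acceptor-only diazoacetate, a 2,6-disubstituted phenol and a donor-bearing benzaldehyde lie outside that scope. Both stereocentres, C7 and C8, are set in the C–C bond-forming event inside a hydrogen-bonded array in which the phosphoric acid holds the enol O–H through P=O and the aldehyde oxygen through P–OH: the binaphthyl pocket of the acid is relied on to choose the faces and thus the absolute (2R,3R) sense, and the erythro relation is expected because the aryl group of the aldehyde turns away from the bulky 2,6-dimethoxyaryloxy group on the enol carbon, the preference that lithium enolates of aryloxyacetates also show towards aromatic aldehydes. The step needs capture to outrun proton transfer and needs O–H attack to beat carbonyl-ylide formation and arene cyclopropanation; the 4-acetoxy group makes the ring A aldehyde more electrophilic, the acid activates it further, the flat phenol is the best nucleophile present, and slow addition of 7 to an excess of 6 keeps the carbenoid concentration low.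

Step 6
Reactants: 10 ethyl (2R,3R)-3-(4-acetoxy-3-methoxyphenyl)-3-hydroxy-2-{4-[2-(tert-butyldimethylsilyloxy)-1,1-dimethoxyethyl]-2,6-dimethoxyphenoxy}propanoate
Product: 11 (1R,2S)-2-{4-[2-(tert-butyldimethylsilyloxy)-1,1-dimethoxyethyl]-2,6-dimethoxyphenoxy}-1-(4-hydroxy-3-methoxyphenyl)propane-1,3-diol
Conditions: LiBH4 (5 equiv), THF, 0 °C to rt; pH 7 phosphate buffer work-up
Reagents that add atoms: none
Why: Borohydride reduction of an ester: the α-aryloxy ester is electrophilic enough for LiBH4 and should go to the primary alcohol C9, the aryl acetate is cleaved reductively in the same flask, ketal and silyl ether are inert to hydride, and neither stereocentre is touched (C8 is now named S only because CH2OH ranks below C7).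

Step 7
Reactants: 11 (1R,2S)-2-{4-[2-(tert-butyldimethylsilyloxy)-1,1-dimethoxyethyl]-2,6-dimethoxyphenoxy}-1-(4-hydroxy-3-methoxyphenyl)propane-1,3-diol
Product: 12 1-(4-{[(1R,2S)-1,3-dihydroxy-1-(4-hydroxy-3-methoxyphenyl)propan-2-yl]oxy}-3,5-dimethoxyphenyl)-2-hydroxyethan-1-one (target)
Conditions: 1 M aq. HCl–THF (1:4), 0 °C to rt, quenched with NaHCO3 as soon as 11 is consumed
Reagents that add atoms: water, O
Why: Acid hydrolysis of a dimethyl ketal and a primary silyl ether: both cleavages pass through oxygen-stabilised cations that form far more easily than the benzylic cation at C7, so a short exposure to cold dilute acid should free the ketol without epimerising C7.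

**Compound list**

1 | acetosyringone, 1-(4-hydroxy-3,5-dimethoxyphenyl)ethan-1-one | CC(=O)c1cc(OC)c(O)c(OC)c1 | starting material
2 | 1-[4-(allyloxy)-3,5-dimethoxyphenyl]ethan-1-one | CC(=O)c1cc(OC)c(OCC=C)c(OC)c1 | intermediate
3 | 2-[4-(allyloxy)-3,5-dimethoxyphenyl]-2,2-dimethoxyethan-1-ol | COc1cc(C(OC)(OC)CO)cc(OC)c1OCC=C | intermediate
4 | tert-butyl{2-[4-(allyloxy)-3,5-dimethoxyphenyl]-2,2-dimethoxyethoxy}dimethylsilane | COc1cc(C(OC)(OC)CO[Si](C)(C)C(C)(C)C)cc(OC)c1OCC=C | intermediate
5 | 4-[2-(tert-butyldimethylsilyloxy)-1,1-dimethoxyethyl]-2,6-dimethoxyphenol (ring B ketal phenol) | COc1cc(C(OC)(OC)CO[Si](C)(C)C(C)(C)C)cc(OC)c1O | intermediate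
6 | 4-formyl-2-methoxyphenyl acetate (vanillin acetate) | COc1cc(C=O)ccc1OC(C)=O | starting material
7 | ethyl diazoacetate | CCOC(=O)C=[N+]=[N-] | starting material
8 | ethoxycarbonyl carbenoid on Rh2(OAc)4 (divalent rhodium, written as its ions) | CCOC(=O)C=[Rh+2].[Rh+2].CC([O-])=O.CC([O-])=O.CC([O-])=O.CC([O-])=O | intermediate
9 | (E)-1-ethoxy-2-{4-[2-(tert-butyldimethylsilyloxy)-1,1-dimethoxyethyl]-2,6-dimethoxyphenoxy}ethen-1-ol (enol form of the oxonium ylide, aryloxy cis to the enol OH) | CCO/C(O)=C/Oc1c(OC)cc(C(OC)(OC)CO[Si](C)(C)C(C)(C)C)cc1OC | intermediate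
10 | ethyl (2R,3R)-3-(4-acetoxy-3-methoxyphenyl)-3-hydroxy-2-{4-[2-(tert-butyldimethylsilyloxy)-1,1-dimethoxyethyl]-2,6-dimethoxyphenoxy}propanoate (erythro) | COc1cc([C@@H](O)[C@H](C(=O)OCC)Oc2c(OC)cc(C(OC)(OC)CO[Si](C)(C)C(C)(C)C)cc2OC)ccc1OC(C)=O | intermediate
11 | (1R,2S)-2-{4-[2-(tert-butyldimethylsilyloxy)-1,1-dimethoxyethyl]-2,6-dimethoxyphenoxy}-1-(4-hydroxy-3-methoxyphenyl)propane-1,3-diol | COc1cc([C@@H](O)[C@H](CO)Oc2c(OC)cc(C(OC)(OC)CO[Si](C)(C)C(C)(C)C)cc2OC)ccc1O | intermediate
12 | 1-(4-{[(1R,2S)-1,3-dihydroxy-1-(4-hydroxy-3-methoxyphenyl)propan-2-yl]oxy}-3,5-dimethoxyphenyl)-2-hydroxyethan-1-one (CNP0282675.1) | COc1cc([C@@H](O)[C@H](CO)Oc2c(OC)cc(C(=O)CO)cc2OC)ccc1O | target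

**Step count and risks**

Total step count: 7. Longest linear sequence: 7 steps (1 to 12).

Steps most likely to fail:

1. Step 5 (proposed new method). The proton shift may outrun the aldol-type capture, so that only O–H insertion occurs. Capture may also occur with poor facial or erythro/threo selectivity, or the acid may consume the diazo ester or open the ketal. Fallback by known, stepwise chemistry, setting out from 5 and returning at 10:
   - Alkylation of 5 with ethyl bromoacetate (K2CO3, acetone, reflux) should give ethyl 2-{4-[2-(tert-butyldimethylsilyloxy)-1,1-dimethoxyethyl]-2,6-dimethoxyphenoxy}acetate F1. This is also the compound that a failed coupling would leave.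
   - Its lithium enolate (LiN(iPr)2, THF, −78 °C) is added to 6 in the classical aryloxyacetate aldol. After chromatographic removal of the threo pair this should give the racemic erythro hydroxy ester F2.
   - Preparative chromatography on a chiral stationary phase then gives the (2R,3R)-enantiomer, which is 10, and the route continues with step 6.

2. Step 7. Ionisation at the p-hydroxybenzylic C7 may compete with ketal and silyl cleavage, which would epimerise C7 or let methanol be captured there. Fallback, setting out from 11 and returning at 12: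
   - Fluoride (TBAF buffered with AcOH, THF, 0 °C) removes only the silyl group to give (1R,2S)-2-[4-(2-hydroxy-1,1-dimethoxyethyl)-2,6-dimethoxyphenoxy]-1-(4-hydroxy-3-methoxyphenyl)propane-1,3-diol F3.
   - The ketal alone is then hydrolysed under buffered conditions (pyridinium p-toluenesulfonate, acetone–water, rt) to 12, so that no mineral acid meets the benzylic alcohol.

3. Step 2. The trivalent-iodine oxidant may attack the allyl double bond or degrade the electron-rich ring instead of reacting with the enolate. Fallback, setting out from 2 and returning at 4, replacing steps 2 and 3: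
   - TBSOTf and Et3N (CH2Cl2, 0 °C) convert 2 into the silyl enol ether {[1-(4-allyloxy-3,5-dimethoxyphenyl)ethenyl]oxy}(tert-butyl)dimethylsilane F4.
   - Rubottom oxidation (mCPBA 1.0 equiv, NaHCO3, CH2Cl2, −20 °C; the enol ether reacts far faster than the allyl group) gives, by silyl migration, 1-[4-(allyloxy)-3,5-dimethoxyphenyl]-2-(tert-butyldimethylsilyloxy)ethan-1-one F5.
   - Noyori ketalisation (MeOSiMe3, TMSOTf cat., CH2Cl2, −78 to −20 °C) then gives 4.

**Further compounds**

F1 | step 5 | ethyl 2-{4-[2-(tert-butyldimethylsilyloxy)-1,1-dimethoxyethyl]-2,6-dimethoxyphenoxy}acetate | CCOC(=O)COc1c(OC)cc(C(OC)(OC)CO[Si](C)(C)C(C)(C)C)cc1OC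
F2 | step 5 | racemic erythro hydroxy ester (10 together with its (2S,3S)-enantiomer) | COc1cc([C@@H](O)[C@H](C(=O)OCC)Oc2c(OC)cc(C(OC)(OC)CO[Si](C)(C)C(C)(C)C)cc2OC)ccc1OC(C)=O.COc1cc([C@H](O)[C@@H](C(=O)OCC)Oc2c(OC)cc(C(OC)(OC)CO[Si](C)(C)C(C)(C)C)cc2OC)ccc1OC(C)=O
F3 | step 7 | (1R,2S)-2-[4-(2-hydroxy-1,1-dimethoxyethyl)-2,6-dimethoxyphenoxy]-1-(4-hydroxy-3-methoxyphenyl)propane-1,3-diol | COc1cc([C@@H](O)[C@H](CO)Oc2c(OC)cc(C(OC)(OC)CO)cc2OC)ccc1O
F4 | step 2 | {[1-(4-allyloxy-3,5-dimethoxyphenyl)ethenyl]oxy}(tert-butyl)dimethylsilane | C=C(O[Si](C)(C)C(C)(C)C)c1cc(OC)c(OCC=C)c(OC)c1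
F5 | step 2 | 1-[4-(allyloxy)-3,5-dimethoxyphenyl]-2-(tert-butyldimethylsilyloxy)ethan-1-one | C=CCOc1c(OC)cc(C(=O)CO[Si](C)(C)C(C)(C)C)cc1OC
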